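Slowness is the thing to watch in this run. The starting material opens to the intermediate with a half-life of 0.37 h, while the intermediate lasts about 0.683 s. The opening is therefore the rate-limiting step, and the clock and the product mix can be reckoned apart.

the same everywhere: starting material 0.050 M; first nucleophile 0.125 M; second nucleophile 0.0525 M

|  | time |
|---|---|
| south | 1.0 h |
| west | 2.0 h |
| north | 4.0 h |

- which of the two there is more of at the end, south (target / solvolysis product)
- which of the two there is more of at the end, west (target / solvolysis product)
- which of the two there is more of at the end, north (target / solvolysis product)
- how much target is there at the end, in percent of the starting material charged: south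
- how much target is there at the end, in percent of the starting material charged: west
- how much target is there at the end, in percent of the starting material charged: north

    intermediate → solvolysis product (k1 = 0.785 s⁻¹)
    first nucleophile → decomposition product (k2 = 9.37 × 10⁻⁷ s⁻¹)
    second nucleophile + intermediate → other capture product (k3 = 2.21 M⁻¹ s⁻¹)
    first nucleophile + intermediate → target (k4 = 4.51 M⁻¹ s⁻¹)
    starting material → intermediate (k5 = 5.27 × 10⁻⁴ s⁻¹)
    target ⇌ isomer of the product (K6 = 0.63, k6 = 4.53 × 10⁻⁴ s⁻¹)

The mix is made each time an intermediate is spent. Solvolysis takes it at 0.785 s⁻¹, the second nucleophile at 0.116 s⁻¹, and the first nucleophile, giving target, at 0.564 s⁻¹ from its charge. I call s the capture share: the target route's rate over the sum of these rates, with c the first nucleophile then present. Solvolysis is faster than capture at the charge, and c falls from there, so I commit to solvolysis product ahead at each of the three times.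

Two extreme flasks can be done in the head. If c never falls, s is 38.5 %. If c has already lost what capture can take, 0.0192 M, it stands at 0.106 M and s is 34.6 %. The real flask runs from the first to the second with c falling about evenly, so I take the mean. Target and isomer of the product then relax with a half-life of 0.164 h, short against 1.0 h, so target keeps 61.3 % of their pool. The mean share times that fraction is 22.4 %, the target plateau I expect once the starting material has opened. Scaled by the starting material opened, it gives me 19.1 % for south, 21.9 % for west and 22.4 % for north. I hold the south figure as a low mark, since the newest target there is still unrelaxed.

The forecast names solvolysis product for south, solvolysis product for west and solvolysis product for north. It gives target at 20.8 % (19.8 % to 21.8 %), 22.2 % (21.2 % to 23.2 %) and 22.5 % (21.5 % to 23.5 %): “the target yield levels off near 22–23%”. It stands above my mark for south.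

The simulation gives target at 20.8 %, 22.3 % and 22.5 %, against solvolysis product at 46.9 %, 54.1 % and 55.4 %, so solvolysis product leads in each flask.

The forecast holds on every count. North reads 22.5 % against the plateau of 22.4 %, and at 40.0 h it still reads 22.5 %, though 74.5 % of its first nucleophile is left at that time. So in north a reading at the plateau means waiting longer adds no target.

Take the neighbour of south charged with 0.050 M of first nucleophile. There s runs from 20.0 % to 16.7 %, so the plateau is 11.3 % and the mark at 1.0 h is 9.57 %. The computed flask reads 10.5 %, above its mark, as south was.

(All constants are made up; the rest is arithmetic.)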